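**Retrosynthetic overview**

1. The acetates go on last. The 2,3-dihydrofuran (ring D) comes from cycloisomerisation of a C13 ethynyl / C16 carbinol pair, and the 6β-hydroxy-7-ketone from a Δ6 alkene by C19-OH-directed epoxidation and oxidative epoxide opening.
2. The spiro-tetrahydrofuran (ring C) is closed by the 9α-hydroxyl opening a C13 epoxide with inversion. C12–C16 is attached by B-alkyl Suzuki–Miyaura coupling to a C9 vinyl group made from the C11 ester, and the 9α-oxygen comes from ester enolate hydroxylation.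
3. Feature the plan rests on: in ring B the C7 carbonyl lies between C6 and C8, C10 carries the angular methyl and C9 carries C11 cis to it. Ring B is therefore the [4+2] adduct of a C5=C6–C7(OSi)=C8 silyloxydiene and an (E)-C9=C10 enoate, and the C1–C4 chain joining C5 to C10 closes ring A in the same step.
4. The triene is assembled from methyl but-2-ynoate (carbocupration, E-enoate), isoprene oxide (iridium-catalysed tert-(hydroxy)prenylation, sets C3/C4) and dimethyl (2-oxobutyl)phosphonate (Horner–Wadsworth–Emmons, diene).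
5. Ring order: A and B together (step 10), then C (step 25), then D (step 28).

Key step: step 10

Remark: atoms are numbered as in labdanes (C1–C10 decalin, C11–C16 on C9, C17 on C8, C18 α and C19 β on C4, C20 on C10); TBS = tert-butyldimethylsilyl, TES = triethylsilyl.
Assumption: (R)-Tol-BINAP is taken as the ligand antipode that gives the (6S,7S)-diol in step 3; if the sense proves opposite, (S)-Tol-BINAP is used and nothing else changes.
Remark: the 3,19-diol is not tied into a six-membered acetal for the cycloaddition; C19 is carried as the aldehyde and O3 as its TBS ether (reason under step 10).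

**Route**

Step 1
Reactants: 1 methyl but-2-ynoate; 2 but-3-enylmagnesium bromide
Product: 4 methyl (2E)-3-methylhepta-2,6-dienoate, via alkenylcopper adduct 3 (not isolated)
Conditions: CuBr·SMe2 (1.0 equiv), THF, −78 °C; then 1; NH4Cl (aq)/MeOH quench at −78 °C
Reagents that add atoms: none
Why: Syn-carbocupration of the ynoate puts the butenyl group and copper cis, and protonation with retention at low temperature gives the E-enoate (C1 trans to C11).

Step 2
Reactants: 4 methyl (2E)-3-methylhepta-2,6-dienoate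
Product: 6 methyl (2E)-6-hydroxy-3-methylhex-2-enoate, via ozonide 5 (not isolated)
Conditions: O3, CH2Cl2, −78 °C (Sudan Red 7B end point); then NaBH4, MeOH, −78 → 0 °C
Reagents that add atoms: ozone, [O-][O+]=O
Why: Indicator-controlled ozonolysis cleaves the isolated terminal alkene faster than the electron-poor enoate, and reductive work-up gives the primary alcohol.

Step 3
Reactants: 6 methyl (2E)-6-hydroxy-3-methylhex-2-enoate; 7 2-methyl-2-vinyloxirane (isoprene oxide, racemic)
Product: 9 methyl (2E,6S,7S)-6-hydroxy-7-(hydroxymethyl)-3,7-dimethylnona-2,8-dienoate, via aldehyde 8 (not isolated)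
Conditions: [Ir(cod)Cl]2 (2.5 mol%), (R)-Tol-BINAP (5 mol%), 4-cyano-3-nitrobenzoic acid (10 mol%), allyl acetate (preformed π-allyl C,O-benzoate complex), K3PO4 (5 mol%), THF, 45 °C
Reagents that add atoms: none
Why: Iridium-catalysed transfer-hydrogenative tert-(hydroxy)prenylation: the alcohol is dehydrogenated to 8, the (E)-σ-allyliridium species from the vinyl epoxide adds through a closed chair transition state (anti relationship of O3 and C19), and the bisphosphine sets the absolute sense at C3 and C4.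

Step 4
Reactants: 9 the (6S,7S)-diol
Product: 10 bis-TBS ether of 9
Conditions: TBSOTf (2.4 equiv), 2,6-lutidine, CH2Cl2, −78 → 0 °C
Reagents that add atoms: tert-butyldimethylsilyl triflate, CC(C)(C)[Si](C)(C)OS(=O)(=O)C(F)(F)F
Why: Silyl triflate silylation protects both the primary and the hindered secondary hydroxyl; no stereocentre is touched.

Step 5
Reactants: 10 bis-TBS ether
Product: 12 C5 aldehyde (8-oxooct-2-enoate), via ozonide 11 (not isolated)
Conditions: O3, CH2Cl2, −78 °C (Sudan Red 7B end point); then PPh3, → rt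
Reagents that add atoms: ozone, [O-][O+]=O
Why: Selective ozonolysis of the vinyl group with reductive work-up gives the non-enolisable α-quaternary aldehyde, so C4 cannot epimerise.

Step 6
Reactants: 12 C5 aldehyde; 13 dimethyl (2-oxobutyl)phosphonate
Product: 14 (E)-enone (C5=C6–C7(=O)–C8H2–C17H3)
Conditions: LiCl, iPr2NEt, MeCN, rt
Reagents that add atoms: none
Why: Horner–Wadsworth–Emmons olefination under Masamune–Roush conditions gives the E-enone from the stabilised phosphonate without disturbing the enoate.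

Step 7
Reactants: 14 (E)-enone
Product: 15 C19 primary alcohol
Conditions: HF·pyridine, pyridine, THF, 0 °C
Reagents that add atoms: none
Why: Buffered fluoride desilylation removes the primary TBS ether much faster than the secondary one flanked by the quaternary carbon.

Step 8
Reactants: 15 C19 primary alcohol
Product: 16 C19 aldehyde
Conditions: Dess–Martin periodinane, CH2Cl2, 0 °C → rt
Reagents that add atoms: none
Why: Dess–Martin oxidation gives the aldehyde, which has no α-hydrogen and so is configurationally fixed at C4.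

Step 9
Reactants: 16 C19 aldehyde
Product: 17 (10Z)-silyl dienol ether (cycloaddition precursor)
Conditions: TBSOTf (1.2 equiv), Et3N (3 equiv), CH2Cl2, −78 → 0 °C
Reagents that add atoms: tert-butyldimethylsilyl triflate, CC(C)(C)[Si](C)(C)OS(=O)(=O)C(F)(F)F
Why: Soft enolisation of the ethyl enone with silyl triflate and amine gives the (Z)-2-silyloxydiene (C17 trans to C6); the hindered, non-enolisable aldehyde is left alone.

Step 10
Reactants: 17 (10Z)-silyl dienol ether
Product: 18 trans-decalin adduct (Δ6, 7-OTBS, 8β-methyl, 9β-CO2Me, 19-oxo)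
Conditions: PhMe (0.01 M), BHT (cat.), sealed tube, 160 °C
Reagents that add atoms: none
Why: Thermal concerted suprafacial [4+2] cycloaddition (intramolecular Diels–Alder reaction of a 1,7,9-decatrienoate; closest known type: thermal cyclisation of 2-silyloxydienes onto tethered (E)-β-methyl enoates to angular-methyl trans-decalins) forms C5–C10 and C8–C9. Ring B is closed by the cycloaddition itself and ring A as the six-membered ring that the C1–C4 tether completes through the same C5–C10 bond, the tether adopting a chair. C9 and C10 follow from the E-enoate (C11 cis to C20), C5 from the ester-endo, tether-exo transition state (trans fusion), and C8 from the (Z)-enol silane (C17 outside, hence 8β, corrected in step 13). The diene face is fixed by ring A: the small sp2 formyl group on C4, not the methyl, takes the axial site syn to the incoming C20, and the C3 OTBS group stays equatorial, so both tether stereocentres favour the 5α,10β adduct; a 3,19-acetal is avoided because its relaxed 1,3-dioxane chair would hold C2 equatorial and lead to the other face. The step needs trans fusion and one diene face; the quaternary C4 and the β-methyl enoate disfavour the cis mode, in which C6 or C9 would have to be axial on ring A. The tether overrides the para orientation that the 7-silyloxy group would prefer, so that group only raises the diene HOMO and the reaction should need about 160 °C.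

Step 11
Reactants: 18 trans-decalin adduct
Product: 19 C19 alcohol
Conditions: NaBH4, MeOH/THF, 0 °C
Reagents that add atoms: none
Why: Borohydride reduction of the aldehyde is chemoselective because the ketone is still masked as its enol silane and the ester is inert.

Step 12
Reactants: 19 C19 alcohol
Product: 20 3β,7,19-tris-TBS compound
Conditions: TBSCl, imidazole, DMF, rt
Reagents that add atoms: tert-butyldimethylsilyl chloride, CC(C)(C)[Si](C)(C)Cl
Why: Standard silylation of the primary neopentyl alcohol.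

Step 13
Reactants: 20 tris-TBS compound
Product: 22 7-ketone with 8α-methyl, via 8β-methyl ketone 21 (not isolated)
Conditions: NaOMe, MeOH/THF, 40 °C
Reagents that add atoms: none
Why: Methoxide cleaves the enol silane and then equilibrates C8 through the enolate to the equatorial 8α-methyl epimer, relieving the syn-diaxial C17/C20 interaction (base-mediated epimerisation), while C9 keeps its equatorial ester.

Step 14
Reactants: 22 7-ketone
Product: 24 Δ6-enol triflate, via potassium enolate 23 (not isolated)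
Conditions: KN(SiMe3)2 (1.05 equiv), THF, −78 °C; then PhNTf2, −78 → 0 °C
Reagents that add atoms: N-phenylbis(trifluoromethanesulfonimide), O=S(=O)(N(c1ccccc1)S(=O)(=O)C(F)(F)F)C(F)(F)F
Why: Kinetic deprotonation takes the C6 methylene rather than the tertiary, shielded C8–H, and O-triflation traps the Δ6 enolate (enol triflate formation).

Step 15
Reactants: 24 Δ6-enol triflate
Product: 25 Δ6 alkene ester
Conditions: Pd(OAc)2 (5 mol%), PPh3, Bu3N, HCO2H, DMF, 60 °C
Reagents that add atoms: none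
Why: Palladium-catalysed formate reduction of the enol triflate gives the alkene, which masks C6/C7 through the base and hydride steps that follow.

Step 16
Reactants: 25 Δ6 alkene ester
Product: 27 9α-hydroxy ester, via potassium ester enolate 26 (not isolated)
Conditions: KN(SiMe3)2, THF, −78 → −40 °C; then 2-(phenylsulfonyl)-3-phenyloxaziridine, −78 °C; NH4Cl (aq)
Reagents that add atoms: 2-(phenylsulfonyl)-3-phenyloxaziridine, O=S(=O)(N1OC1c1ccccc1)c1ccccc1
Why: Enolate hydroxylation with an N-sulfonyloxaziridine (Davis oxidation): the exocyclic C9 enolate is attacked on the α face, anti to the axial C20 methyl, giving 9α-OH.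

Step 17
Reactants: 27 9α-hydroxy ester
Product: 28 9α-OTES ester
Conditions: TESOTf, 2,6-lutidine, CH2Cl2, 0 °C
Reagents that add atoms: triethylsilyl triflate, CC[Si](CC)(CC)OS(=O)(=O)C(F)(F)F
Why: Silyl triflate silylation caps the hindered tertiary alcohol so that it cannot open the C13 epoxide prematurely or trigger an α-ketol shift.

Step 18
Reactants: 28 9α-OTES ester
Product: 29 C11 aldehyde
Conditions: iBu2AlH, CH2Cl2, −78 °C; potassium sodium tartrate (aq)
Reagents that add atoms: none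
Why: Partial reduction of the hindered α-silyloxy ester stops at the aldehyde because the chelated tetrahedral aluminate survives until work-up.

Step 19
Reactants: 29 C11 aldehyde
Product: 30 C9 vinyl compound (C11=C12)
Conditions: Ph3PCH3Br, KN(SiMe3)2, THF, 0 °C → rt
Reagents that add atoms: methyltriphenylphosphonium bromide, C[P+](c1ccccc1)(c1ccccc1)c1ccccc1.[Br-]
Why: Wittig methylenation of the non-enolisable aldehyde adds C12.

Step 20
Reactants: 30 C9 vinyl compound; 31 2-bromoprop-2-en-1-ol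
Product: 33 2-substituted allylic alcohol (C13=C16H2, C14H2OH), via B-alkyl-9-BBN borane 32 (not isolated)
Conditions: 9-BBN-H, THF, rt → 50 °C; then 31, Pd(dppf)Cl2 (5 mol%), AsPh3, Cs2CO3, DMF/H2O, rt
Reagents that add atoms: none
Why: Anti-Markovnikov hydroboration of the terminal vinyl group (the ring Δ6 alkene is far slower) followed by B-alkyl Suzuki–Miyaura coupling with the vinyl bromide joins C12 to C13.

Step 21
Reactants: 33 allylic alcohol
Product: 34 (13S)-13,16-epoxy alcohol
Conditions: Ti(OiPr)4 (10 mol%), L-(+)-diethyl tartrate (12 mol%), tBuOOH, 4 Å molecular sieves, CH2Cl2, −20 °C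
Reagents that add atoms: tert-butyl hydroperoxide, CC(C)(C)OO
Why: Sharpless asymmetric epoxidation of the 2-substituted allylic alcohol: the L-(+)-tartrate complex delivers oxygen to one face under reagent control, giving the (S)-epoxide that fixes C13.

Step 22
Reactants: 34 epoxy alcohol
Product: 35 epoxy aldehyde
Conditions: Dess–Martin periodinane, pyridine, CH2Cl2, 0 °C
Reagents that add atoms: none
Why: Buffered Dess–Martin oxidation gives the α-quaternary epoxy aldehyde, which cannot epimerise.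

Step 23
Reactants: 35 epoxy aldehyde
Product: 36 (13S)-epoxy alkyne
Conditions: dimethyl (1-diazo-2-oxopropyl)phosphonate, K2CO3, MeOH, 0 °C → rt
Reagents that add atoms: dimethyl (1-diazo-2-oxopropyl)phosphonate, CC(=O)C(=[N+]=[N-])P(=O)(OC)OC
Why: Ohira–Bestmann (Seyferth–Gilbert) homologation turns C14 into the alkyne and adds C15, which distinguishes the two one-carbon arms on C13.

Step 24
Reactants: 36 epoxy alkyne
Product: 37 3β,9α,19-triol epoxy alkyne
Conditions: Bu4NF, THF, rt → 40 °C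
Reagents that add atoms: none
Why: Fluoride removes the TES and both TBS groups under non-acidic conditions that leave the epoxide closed.

Step 25
Reactants: 37 triol epoxy alkyne
Product: 38 (13R)-9α,13-epoxy-14-yne-3β,16,19-triol (ring C closed)
Conditions: CSA (10 mol%), CH2Cl2, 0 °C
Reagents that add atoms: none
Why: Acid-catalysed 5-exo epoxide opening by the 9α-hydroxyl at the tertiary propargylic C13 with inversion gives the 13R spiro-tetrahydrofuran and frees the C16 carbinol.

Step 26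
Reactants: 38 spiro-tetrahydrofuran triol
Product: 39 6β,7β-epoxide
Conditions: VO(acac)2 (5 mol%), tBuOOH, CH2Cl2, 0 °C → rt
Reagents that add atoms: tert-butyl hydroperoxide, CC(C)(C)OO
Why: Hydroxyl-directed epoxidation: the axial C19 alkoxide bound to vanadium sits over the β face of C6=C7 (bishomoallylic delivery), so oxygen enters syn to C19 against the steric bias.

Step 27
Reactants: 39 6β,7β-epoxide
Product: 41 6β-hydroxy-7-ketone, via alkoxysulfonium triflate 40 (not isolated)
Conditions: DMSO, TfOH (1.1 equiv), rt; then iPr2NEt, 0 °C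
Reagents that add atoms: dimethyl sulfoxide, CS(C)=O
Why: Oxidative epoxide opening with DMSO (Kornblum-type): trans-diaxial attack at C7 from the α face (Fürst–Plattner) leaves the 6β-oxygen in place, and base collapses the alkoxysulfonium salt to the C7 ketone without enolising C6.

Step 28
Reactants: 41 6β-hydroxy-7-ketone
Product: 42 (13R)-9α,13:15,16-diepoxy-3β,6β,19-trihydroxylabd-14-en-7-one (ring D closed)
Conditions: Mo(CO)6 (25 mol%), Et3N, Et2O, hν (350 nm); then 41, rt
Reagents that add atoms: none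
Why: Endo-selective cycloisomerisation of the 1-alkyn-4-ol through a molybdenum vinylidene adds the C16 hydroxyl to C15 and gives the 2,3-dihydrofuran under basic conditions that the enol ether tolerates.

Step 29
Reactants: 42 trihydroxy dihydrofuran
Product: 43 (13R)-3β,19-diacetoxy-9α,13:15,16-diepoxy-6β-hydroxylabd-14-en-7-one (target, CNP0317137.1)
Conditions: Ac2O (2.2 equiv), pyridine, CH2Cl2, 0 °C → rt; NaHCO3 (aq) work-up
Reagents that add atoms: acetic anhydride, CC(=O)OC(C)=O
Why: Acylation takes the primary C19 and equatorial C3 hydroxyls, while the axial 6β-hydroxyl, flanked by C19 and C20 and hydrogen-bonded to the ketone, should stay free; the basic medium protects the enol ether.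

**Compound list**

1 | methyl but-2-ynoate | CC#CC(=O)OC | starting material
2 | but-3-enylmagnesium bromide | C=CCC[Mg]Br | starting material
3 | methyl (2Z)-2-cuprio-3-methylhepta-2,6-dienoate (alkenylcopper adduct) | C=CCC/C(C)=C(\[Cu])C(=O)OC | intermediate
4 | methyl (2E)-3-methylhepta-2,6-dienoate | C=CCC/C(C)=C/C(=O)OC | intermediate
5 | methyl (2E)-3-methyl-5-(1,2,4-trioxolan-3-yl)pent-2-enoate (ozonide) | COC(=O)/C=C(C)/CCC1OCOO1 | intermediate
6 | methyl (2E)-6-hydroxy-3-methylhex-2-enoate | OCCC/C(C)=C/C(=O)OC | intermediate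
7 | 2-methyl-2-vinyloxirane (isoprene oxide, racemic) | CC1(C=C)CO1 | starting material
8 | methyl (2E)-3-methyl-6-oxohex-2-enoate | O=CCC/C(C)=C/C(=O)OC | intermediate
9 | methyl (2E,6S,7S)-6-hydroxy-7-(hydroxymethyl)-3,7-dimethylnona-2,8-dienoate | OC[C@](C)(C=C)[C@@H](O)CC/C(C)=C/C(=O)OC | intermediate
10 | methyl (2E,6S,7S)-6-(TBS-oxy)-7-[(TBS-oxy)methyl]-3,7-dimethylnona-2,8-dienoate | CC(C)(C)[Si](C)(C)OC[C@](C)(C=C)[C@@H](O[Si](C)(C)C(C)(C)C)CC/C(C)=C/C(=O)OC | intermediate
11 | ozonide of 10 (1,2,4-trioxolan-3-yl in place of vinyl) | CC(C)(C)[Si](C)(C)OC[C@](C)(C1OCOO1)[C@@H](O[Si](C)(C)C(C)(C)C)CC/C(C)=C/C(=O)OC | intermediate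
12 | methyl (2E,6S,7S)-6-(TBS-oxy)-7-[(TBS-oxy)methyl]-3,7-dimethyl-8-oxooct-2-enoate | CC(C)(C)[Si](C)(C)OC[C@](C)(C=O)[C@@H](O[Si](C)(C)C(C)(C)C)CC/C(C)=C/C(=O)OC | intermediate
13 | dimethyl (2-oxobutyl)phosphonate | CCC(=O)CP(=O)(OC)OC | starting material
14 | methyl (2E,6S,7S,8E)-6-(TBS-oxy)-7-[(TBS-oxy)methyl]-3,7-dimethyl-10-oxododeca-2,8-dienoate | CC(C)(C)[Si](C)(C)OC[C@](C)(/C=C/C(=O)CC)[C@@H](O[Si](C)(C)C(C)(C)C)CC/C(C)=C/C(=O)OC | intermediate
15 | methyl (2E,6S,7S,8E)-6-(TBS-oxy)-7-(hydroxymethyl)-3,7-dimethyl-10-oxododeca-2,8-dienoate | OC[C@](C)(/C=C/C(=O)CC)[C@@H](O[Si](C)(C)C(C)(C)C)CC/C(C)=C/C(=O)OC | intermediate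
16 | methyl (2E,6S,7R,8E)-7-formyl-6-(TBS-oxy)-3,7-dimethyl-10-oxododeca-2,8-dienoate | O=C[C@](C)(/C=C/C(=O)CC)[C@@H](O[Si](C)(C)C(C)(C)C)CC/C(C)=C/C(=O)OC | intermediate
17 | methyl (2E,6S,7R,8E,10Z)-7-formyl-6,10-bis(TBS-oxy)-3,7-dimethyldodeca-2,8,10-trienoate | O=C[C@](C)(/C=C/C(O[Si](C)(C)C(C)(C)C)=C/C)[C@@H](O[Si](C)(C)C(C)(C)C)CC/C(C)=C/C(=O)OC | intermediate
18 | methyl 3β,7-bis(TBS-oxy)-19-oxo-12,13,14,15,16-pentanorlabd-6-en-11-oate (5αH, 8β-methyl, 9αH) | O=C[C@@]1(C)[C@@H](O[Si](C)(C)C(C)(C)C)CC[C@@]2(C)[C@H]1C=C(O[Si](C)(C)C(C)(C)C)[C@H](C)[C@@H]2C(=O)OC | intermediate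
19 | methyl 19-hydroxy-3β,7-bis(TBS-oxy)-12,13,14,15,16-pentanorlabd-6-en-11-oate (8β-methyl) | OC[C@@]1(C)[C@@H](O[Si](C)(C)C(C)(C)C)CC[C@@]2(C)[C@H]1C=C(O[Si](C)(C)C(C)(C)C)[C@H](C)[C@@H]2C(=O)OC | intermediate
20 | methyl 3β,7,19-tris(TBS-oxy)-12,13,14,15,16-pentanorlabd-6-en-11-oate (8β-methyl) | CC(C)(C)[Si](C)(C)OC[C@@]1(C)[C@@H](O[Si](C)(C)C(C)(C)C)CC[C@@]2(C)[C@H]1C=C(O[Si](C)(C)C(C)(C)C)[C@H](C)[C@@H]2C(=O)OC | intermediate
21 | methyl 3β,19-bis(TBS-oxy)-7-oxo-12,13,14,15,16-pentanorlabdan-11-oate, 8β-methyl epimer | CC(C)(C)[Si](C)(C)OC[C@@]1(C)[C@@H](O[Si](C)(C)C(C)(C)C)CC[C@@]2(C)[C@H]1CC(=O)[C@H](C)[C@@H]2C(=O)OC | intermediate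
22 | methyl 3β,19-bis(TBS-oxy)-7-oxo-12,13,14,15,16-pentanorlabdan-11-oate (8α-methyl, 9αH) | CC(C)(C)[Si](C)(C)OC[C@@]1(C)[C@@H](O[Si](C)(C)C(C)(C)C)CC[C@@]2(C)[C@H]1CC(=O)[C@@H](C)[C@@H]2C(=O)OC | intermediate
23 | potassium Δ6-enolate of 22 | CC(C)(C)[Si](C)(C)OC[C@@]1(C)[C@@H](O[Si](C)(C)C(C)(C)C)CC[C@@]2(C)[C@H]1C=C([O-])[C@@H](C)[C@@H]2C(=O)OC.[K+] | intermediate
24 | methyl 3β,19-bis(TBS-oxy)-7-(trifluoromethylsulfonyloxy)-12,13,14,15,16-pentanorlabd-6-en-11-oate | CC(C)(C)[Si](C)(C)OC[C@@]1(C)[C@@H](O[Si](C)(C)C(C)(C)C)CC[C@@]2(C)[C@H]1C=C(OS(=O)(=O)C(F)(F)F)[C@@H](C)[C@@H]2C(=O)OC | intermediate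
25 | methyl 3β,19-bis(TBS-oxy)-12,13,14,15,16-pentanorlabd-6-en-11-oate (8α-methyl, 9αH) | CC(C)(C)[Si](C)(C)OC[C@@]1(C)[C@@H](O[Si](C)(C)C(C)(C)C)CC[C@@]2(C)[C@H]1C=C[C@@H](C)[C@@H]2C(=O)OC | intermediate
26 | potassium ester enolate of 25 (C9=C11) | CC(C)(C)[Si](C)(C)OC[C@@]1(C)[C@@H](O[Si](C)(C)C(C)(C)C)CC[C@@]2(C)[C@H]1C=C[C@@H](C)C2=C([O-])OC.[K+] | intermediate
27 | methyl 9α-hydroxy-3β,19-bis(TBS-oxy)-12,13,14,15,16-pentanorlabd-6-en-11-oate | CC(C)(C)[Si](C)(C)OC[C@@]1(C)[C@@H](O[Si](C)(C)C(C)(C)C)CC[C@@]2(C)[C@H]1C=C[C@@H](C)[C@]2(O)C(=O)OC | intermediate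
28 | methyl 9α-(TES-oxy)-3β,19-bis(TBS-oxy)-12,13,14,15,16-pentanorlabd-6-en-11-oate | CC(C)(C)[Si](C)(C)OC[C@@]1(C)[C@@H](O[Si](C)(C)C(C)(C)C)CC[C@@]2(C)[C@H]1C=C[C@@H](C)[C@]2(O[Si](CC)(CC)CC)C(=O)OC | intermediate
29 | 9α-(TES-oxy)-3β,19-bis(TBS-oxy)-12,13,14,15,16-pentanorlabd-6-en-11-al | CC(C)(C)[Si](C)(C)OC[C@@]1(C)[C@@H](O[Si](C)(C)C(C)(C)C)CC[C@@]2(C)[C@H]1C=C[C@@H](C)[C@]2(O[Si](CC)(CC)CC)C=O | intermediate
30 | 9α-(TES-oxy)-3β,19-bis(TBS-oxy)-13,14,15,16-tetranorlabda-6,11-diene | CC(C)(C)[Si](C)(C)OC[C@@]1(C)[C@@H](O[Si](C)(C)C(C)(C)C)CC[C@@]2(C)[C@H]1C=C[C@@H](C)[C@]2(O[Si](CC)(CC)CC)C=C | intermediate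
31 | 2-bromoprop-2-en-1-ol | C=C(Br)CO | starting material
32 | 12-(9-borabicyclo[3.3.1]nonan-9-yl)-9α-(TES-oxy)-3β,19-bis(TBS-oxy)-13,14,15,16-tetranorlabd-6-ene | CC(C)(C)[Si](C)(C)OC[C@@]1(C)[C@@H](O[Si](C)(C)C(C)(C)C)CC[C@@]2(C)[C@H]1C=C[C@@H](C)[C@]2(O[Si](CC)(CC)CC)CCB3C4CCCC3CCC4 | intermediate
33 | 9α-(TES-oxy)-3β,19-bis(TBS-oxy)-15-norlabda-6,13(16)-dien-14-ol | CC(C)(C)[Si](C)(C)OC[C@@]1(C)[C@@H](O[Si](C)(C)C(C)(C)C)CC[C@@]2(C)[C@H]1C=C[C@@H](C)[C@]2(O[Si](CC)(CC)CC)CCC(=C)CO | intermediate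
34 | (13S)-13,16-epoxy-9α-(TES-oxy)-3β,19-bis(TBS-oxy)-15-norlabd-6-en-14-ol | CC(C)(C)[Si](C)(C)OC[C@@]1(C)[C@@H](O[Si](C)(C)C(C)(C)C)CC[C@@]2(C)[C@H]1C=C[C@@H](C)[C@]2(O[Si](CC)(CC)CC)CC[C@@]3(CO3)CO | intermediate
35 | 13,16-epoxy-9α-(TES-oxy)-3β,19-bis(TBS-oxy)-15-norlabd-6-en-14-al (C13 geometry as in 34; 13R by priority change) | CC(C)(C)[Si](C)(C)OC[C@@]1(C)[C@@H](O[Si](C)(C)C(C)(C)C)CC[C@@]2(C)[C@H]1C=C[C@@H](C)[C@]2(O[Si](CC)(CC)CC)CC[C@@]3(CO3)C=O | intermediate
36 | (13S)-13,16-epoxy-9α-(TES-oxy)-3β,19-bis(TBS-oxy)labd-6-en-14-yne | CC(C)(C)[Si](C)(C)OC[C@@]1(C)[C@@H](O[Si](C)(C)C(C)(C)C)CC[C@@]2(C)[C@H]1C=C[C@@H](C)[C@]2(O[Si](CC)(CC)CC)CC[C@@]3(CO3)C#C | intermediate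
37 | (13S)-13,16-epoxylabd-6-en-14-yne-3β,9α,19-triol | OC[C@@]1(C)[C@@H](O)CC[C@@]2(C)[C@H]1C=C[C@@H](C)[C@]2(O)CC[C@@]3(CO3)C#C | intermediate
38 | (13R)-9α,13-epoxylabd-6-en-14-yne-3β,16,19-triol | OC[C@@]1(C)[C@@H](O)CC[C@@]2(C)[C@H]1C=C[C@@H](C)[C@]21CC[C@](CO)(C#C)O1 | intermediate
39 | (13R)-6β,7β:9α,13-diepoxylabd-14-yne-3β,16,19-triol | OC[C@@]1(C)[C@@H](O)CC[C@@]2(C)[C@H]1[C@@H]3O[C@@H]3[C@@H](C)[C@]21CC[C@](CO)(C#C)O1 | intermediate
40 | (13R)-7α-[(dimethylsulfonio)oxy]-9α,13-epoxylabd-14-yne-3β,6β,16,19-tetrol triflate | OC[C@@]1(C)[C@@H](O)CC[C@@]2(C)[C@H]1[C@H](O)[C@@H](O[S+](C)C)[C@@H](C)[C@]21CC[C@](CO)(C#C)O1.[O-]S(=O)(=O)C(F)(F)F | intermediate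
41 | (13R)-9α,13-epoxy-3β,6β,16,19-tetrahydroxylabd-14-yn-7-one | OC[C@@]1(C)[C@@H](O)CC[C@@]2(C)[C@H]1[C@H](O)C(=O)[C@@H](C)[C@]21CC[C@](CO)(C#C)O1 | intermediate
42 | (13R)-9α,13:15,16-diepoxy-3β,6β,19-trihydroxylabd-14-en-7-one | OC[C@@]1(C)[C@@H](O)CC[C@@]2(C)[C@H]1[C@H](O)C(=O)[C@@H](C)[C@]21CC[C@]2(C=COC2)O1 | intermediate
43 | (13R)-3β,19-diacetoxy-9α,13:15,16-diepoxy-6β-hydroxylabd-14-en-7-one (CNP0317137.1) | CC(=O)OC[C@@]1(C)[C@@H](OC(C)=O)CC[C@@]2(C)[C@H]1[C@H](O)C(=O)[C@@H](C)[C@]21CC[C@]2(C=COC2)O1 | target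

**Step count**

Total steps: 29. Longest linear sequence: 29 steps (1 → 43).

**Steps most likely to fail**

Step 10. The cycloaddition has to be forced: it forms a bond between C5 and the fully substituted C10, and the tether imposes the orientation the silyloxy group does not prefer. Under these conditions the ester-endo preference may erode so that cis-fused adduct forms, and the chair bias of ring A may not separate the two diene faces completely. The fallback takes C5 out of the cycloaddition. It sets out from 20, used with whatever ring-fusion composition steps 10–12 deliver. Saegusa–Ito dehydrogenation of the enol silane (Pd(OAc)2, DMSO, O2) gives the Δ5-en-7-one F1, in which fusion isomers of the same C10 configuration converge. Hydrogenation (H2, Pd/C, EtOAc) then adds to the open α face, the β face being shielded by C19 and C20, and sets 5αH. This gives the ketone as 21 and 22, and the route is rejoined at 22 after the methoxide treatment of step 13. Adducts from the other enoate face cannot be converged and would be removed by chromatography at 22.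

Step 27. The acid-promoted opening of the 6β,7β-epoxide by DMSO may be diverted by ionisation of the tertiary propargylic C13–O bond, by a hydride shift to a ketone without the hydroxyl, or by attack at C6. The fallback replaces the acidic opening by a nucleophilic one and sets out from 39. PhSNa (EtOH, 60 °C) opens the epoxide trans-diaxially at C7 from the α face to give the β-hydroxy sulfide F2. NaIO4 (MeOH/H2O) oxidises it to the sulfoxide F3. Pummerer rearrangement (trifluoroacetic anhydride, 2,6-lutidine, CH2Cl2, 0 °C), followed by NaHCO3 (aq)/MeOH to hydrolyse the α-acyloxy sulfide and the transient trifluoroacetates, gives the C7 ketone. The fallback comes back to the route at 41.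

Step 16. Deprotonation of the tertiary C9–H, wedged between C8 and the quaternary C10, may be incomplete, and the enolate may add to the sulfonimine by-product instead of being hydroxylated. The fallback moves the oxidation to an aldehyde enol silane and sets out from 25. LiAlH4 (THF, 0 °C) gives the primary alcohol F4, and Dess–Martin oxidation gives the aldehyde F5. Soft enolisation (TESOTf, Et3N, CH2Cl2) gives the C9=C11 enol silane F6. Rubottom oxidation with dimethyldioxirane (1 equiv, acetone/CH2Cl2, −78 °C) epoxidises it on the α face, and silyl migration delivers the 9α-TES-oxy aldehyde. The fallback comes back to the route at 29.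

**Further compounds**

F1 | step 10 | methyl 3β,19-bis(TBS-oxy)-7-oxo-12,13,14,15,16-pentanorlabd-5-en-11-oate (C8 unspecified) | CC(C)(C)[Si](C)(C)OC[C@@]1(C)[C@@H](O[Si](C)(C)C(C)(C)C)CC[C@@]2(C)C1=CC(=O)C(C)[C@@H]2C(=O)OC
F2 | step 27 | (13R)-9α,13-epoxy-7α-(phenylsulfanyl)labd-14-yne-3β,6β,16,19-tetrol | OC[C@@]1(C)[C@@H](O)CC[C@@]2(C)[C@H]1[C@H](O)[C@@H](Sc3ccccc3)[C@@H](C)[C@]21CC[C@](CO)(C#C)O1
F3 | step 27 | (13R)-9α,13-epoxy-7α-(phenylsulfinyl)labd-14-yne-3β,6β,16,19-tetrol | OC[C@@]1(C)[C@@H](O)CC[C@@]2(C)[C@H]1[C@H](O)[C@@H](S(=O)c3ccccc3)[C@@H](C)[C@]21CC[C@](CO)(C#C)O1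
F4 | step 16 | 3β,19-bis(TBS-oxy)-12,13,14,15,16-pentanorlabd-6-en-11-ol (9αH) | CC(C)(C)[Si](C)(C)OC[C@@]1(C)[C@@H](O[Si](C)(C)C(C)(C)C)CC[C@@]2(C)[C@H]1C=C[C@@H](C)[C@@H]2CO
F5 | step 16 | 3β,19-bis(TBS-oxy)-12,13,14,15,16-pentanorlabd-6-en-11-al (9αH) | CC(C)(C)[Si](C)(C)OC[C@@]1(C)[C@@H](O[Si](C)(C)C(C)(C)C)CC[C@@]2(C)[C@H]1C=C[C@@H](C)[C@@H]2C=O
F6 | step 16 | 11-(TES-oxy)-3β,19-bis(TBS-oxy)-12,13,14,15,16-pentanorlabda-6,9(11)-diene | CC(C)(C)[Si](C)(C)OC[C@@]1(C)[C@@H](O[Si](C)(C)C(C)(C)C)CC[C@@]2(C)[C@H]1C=C[C@@H](C)C2=CO[Si](CC)(CC)CC
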